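The route rests on cutting the enol ether double bond C2=C3 of the 2,3-dihydrofuran ring (O, C3, C2, C1, C10). C3 is a carboxyl carbon in disguise, so this ring is the ester of the C10 tertiary alcohol, which carries the C1–C2 allyl group, with the C3–C6 hydroxy acid. One titanium-alkylidene carbonyl–olefin cyclisation forms C2=C3, closes the ring and unites both carbinol carbons (C10, C4) under basic, aprotic conditions. Its precursor is the doubly hindered tertiary homoallyl ester with silyl ethers at O9, O4 and O6. The ten-membered ring is closed afterwards at C8=C9 by a vinylogous aldol condensation onto a bromobutenolide.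

Key step: step 7

Numbering: ten-membered carbocycle C1 (CH2), C2=C3, C4 (C–OH, CH3), C5 (CH2), C6 (CH–OAc), C7, C8, C9 (=CH), C10 (C–O, CH3). An oxygen bridges C3 and C10 (dihydrofuran ring O/C3/C2/C1/C10). The butenolide ring is C7=C11–C12(=O)–O–C8, and C13 is the CH2OAc on C11. O4, O6 and O9 are the oxygens on those carbons.

Remark on configuration: the target SMILES reads 4S, 6S, 10S with an E C8=C9 bond (C10 cis to C7). The carbinol stereocentres are C10 and C4; C9 and C6 are primary CH2–O carbons at the key-step stage.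

Remark on protecting groups: O6 carries the most labile group (primary triethylsilyl), so only one selective desilylation is needed. The tert-butyldiphenylsilyl group on O9 and the tertiary triethylsilyl group on O4 are later removed together.

Remark on acid: while O6 is a free hydroxyl (12, 15, 17) acid could add it to C3 of the enol ether as a five-membered spiroketal, so these compounds are kept under basic or buffered conditions.

Assumption: compounds 1, 4, 14 and (tributylstannyl)methanol are purchased, 1 and 4 in enantiopure form.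

Step 1
Reactants: 1 (R)-2-methylglycidol
Product: 2 tert-butyl{[(2S)-2-methyloxiran-2-yl]methoxy}diphenylsilane
Conditions: TBDPSCl, imidazole, CH2Cl2, 0 °C → rt
Reagents that add atoms: tert-butyl(chloro)diphenylsilane, CC(C)(C)[Si](Cl)(c1ccccc1)c1ccccc1
Why: Silylation of the primary hydroxyl with a bulky silyl chloride under imidazole catalysis leaves the epoxide and its stereocentre untouched (the descriptor changes from R to S only through the priority rules).

Step 2
Reactants: 2 tert-butyl{[(2S)-2-methyloxiran-2-yl]methoxy}diphenylsilane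
Product: 3 (2S)-1-[tert-butyl(diphenyl)silyl]oxy-2-methylpent-4-en-2-ol
Conditions: CH2=CHMgBr, CuI (cat.), THF, −30 → 0 °C; aq. NH4Cl
Reagents that add atoms: vinylmagnesium bromide, C=C[Mg]Br
Why: Copper-catalysed Grignard opening of the 2,2-disubstituted epoxide (SN2) occurs at the unsubstituted CH2 carbon, so the epoxide CH2 and the vinyl group become the C1–C2 allyl unit and the quaternary carbon C10 keeps its configuration.

Step 3
Reactants: 4 (S)-citramalic acid
Product: 5 2-[(4S)-2,2,4-trimethyl-5-oxo-1,3-dioxolan-4-yl]acetic acid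
Conditions: Me2C(OMe)2, TsOH (cat.), acetone, rt
Reagents that add atoms: 2,2-dimethoxypropane, COC(C)(C)OC
Why: Acid-catalysed transacetalisation ties the α-hydroxy acid into the five-membered 1,3-dioxolan-4-one in preference to the six-membered alternative, which protects O4 and the C3 carboxyl at once, activates C3 as an acyl donor and leaves only the C6 carboxyl free; C4 is not involved.

Step 4
Reactants: 5 2-[(4S)-2,2,4-trimethyl-5-oxo-1,3-dioxolan-4-yl]acetic acid
Product: 6 (5S)-5-(2-hydroxyethyl)-2,2,5-trimethyl-1,3-dioxolan-4-one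
Conditions: BH3·SMe2, THF, 0 °C → rt; MeOH
Reagents that add atoms: none
Why: Borane reduction of a carboxylic acid (through the acyloxyborane) is much faster than reduction of the lactone-type carbonyl, so the C6 primary alcohol is formed chemoselectively.

Step 5
Reactants: 6 (5S)-5-(2-hydroxyethyl)-2,2,5-trimethyl-1,3-dioxolan-4-one
Product: 7 (5S)-2,2,5-trimethyl-5-[2-(triethylsilyloxy)ethyl]-1,3-dioxolan-4-one
Conditions: TESCl, imidazole, CH2Cl2, 0 °C
Reagents that add atoms: chlorotriethylsilane, CC[Si](Cl)(CC)CC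
Why: Standard silyl ether formation at the primary alcohol under mildly basic conditions, done at once so that the hydroxyl cannot attack the dioxolanone carbonyl and lactonise.

Step 6
Reactants: 3 (2S)-1-[tert-butyl(diphenyl)silyl]oxy-2-methylpent-4-en-2-ol; 7 (5S)-2,2,5-trimethyl-5-[2-(triethylsilyloxy)ethyl]-1,3-dioxolan-4-one
Product: 10 (2S)-1-[tert-butyl(diphenyl)silyl]oxy-2-methylpent-4-en-2-yl (2S)-2-methyl-2,4-bis(triethylsilyloxy)butanoate, via potassium alkoxide 8 (not isolated), via ester alkoxide 9 (not isolated)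
Conditions: KN(SiMe3)2, THF, −78 °C; 7, −78 → −30 °C; TESCl, −30 → 0 °C
Reagents that add atoms: chlorotriethylsilane, CC[Si](Cl)(CC)CC
Why: Alkoxide transacylation (addition–elimination) at the tied-back, activated dioxolanone carbonyl expels acetone and gives the more stabilised α-ester alkoxide 9, which is the least hindered way to join two fully substituted carbinol carbons through an ester; the α-carbon cannot enolise, both stereocentres are untouched, and silylation of 9 in the same flask forestalls silyl shifts and lactonisation.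

Step 7
Reactants: 10 (2S)-1-[tert-butyl(diphenyl)silyl]oxy-2-methylpent-4-en-2-yl (2S)-2-methyl-2,4-bis(triethylsilyloxy)butanoate
Product: 11 tert-butyl({(2S)-2-methyl-5-[(2S)-2,4-bis(triethylsilyloxy)butan-2-yl]-2,3-dihydrofuran-2-yl}methoxy)diphenylsilane
Conditions: TiCl4, TMEDA, Zn, PbCl2 (cat.), CH3CHBr2, THF/CH2Cl2, 0 → 65 °C; aq. K2CO3
Reagents that add atoms: none
Why: The titanium ethylidene made from CH3CHBr2, TiCl4 and Zn undergoes [2+2] cycloaddition and cycloreversion with the terminal alkene (propene is lost) to place a titanium alkylidene on C2, which adds across the ester carbonyl C3=O to an oxatitanacyclobutane that collapses to C2=C3 and a titanium oxo species; the other order, ethylidenation of the ester followed by enol ether–olefin metathesis, leads to the same product. The closest known reaction type is the olefinic-ester cyclisation (ring-closing carbonyl–olefin metathesis) with Takai–Utimoto reagents to cyclic enol ethers. The dihydrofuran closes as a five-membered ring by intramolecular carbonyl olefination with the new double bond endocyclic, and the geminal substitution at C10 and C4 favours the folded conformer. No stereocentre is formed, and C10 and C4 are quaternary and cannot epimerise. The step needs chemoselectivity for cyclisation over simple ethylidenation of the ester, which is secured because the unhindered terminal alkene is the first site the reagent reaches while the ester is shielded on both sides, the ring is five-membered, and the substrate carries only silyl ethers and no other carbonyl group; the acid-labile enol ether is formed under basic, aprotic conditions.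

Step 8
Reactants: 11 tert-butyl({(2S)-2-methyl-5-[(2S)-2,4-bis(triethylsilyloxy)butan-2-yl]-2,3-dihydrofuran-2-yl}methoxy)diphenylsilane
Product: 12 (3S)-3-[(5S)-5-{[tert-butyl(diphenyl)silyl]oxymethyl}-5-methyl-4,5-dihydrofuran-2-yl]-3-(triethylsilyloxy)butan-1-ol
Conditions: TBAF, AcOH (1:1), THF, −20 → 0 °C
Reagents that add atoms: none
Why: Fluoride-induced desilylation is far faster for the unhindered primary triethylsilyl ether than for the tertiary triethylsilyl ether or the bulky silyl ether at the neopentyl position, and the acetic acid buffer keeps the medium neither acidic enough to protonate the enol ether nor basic enough for silyl migration.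

Step 9
Reactants: 12 (3S)-3-[(5S)-5-{[tert-butyl(diphenyl)silyl]oxymethyl}-5-methyl-4,5-dihydrofuran-2-yl]-3-(triethylsilyloxy)butan-1-ol
Product: 13 (3S)-3-[(5S)-5-{[tert-butyl(diphenyl)silyl]oxymethyl}-5-methyl-4,5-dihydrofuran-2-yl]-3-(triethylsilyloxy)butanal
Conditions: SO3·pyridine, DMSO, i-Pr2NEt, CH2Cl2, 0 °C
Reagents that add atoms: none
Why: Parikh–Doering oxidation (activated dimethyl sulfoxide under amine base) should give the aldehyde without over-oxidation and without any acid that could add the free O6 hydroxyl to the enol ether.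

Step 10
Reactants: 13 (3S)-3-[(5S)-5-{[tert-butyl(diphenyl)silyl]oxymethyl}-5-methyl-4,5-dihydrofuran-2-yl]-3-(triethylsilyloxy)butanal; 14 3,4-dibromofuran-2(5H)-one
Product: 15 3-bromo-4-{(1RS,3S)-3-[(5S)-5-{[tert-butyl(diphenyl)silyl]oxymethyl}-5-methyl-4,5-dihydrofuran-2-yl]-1-hydroxy-3-(triethylsilyloxy)butyl}furan-2(5H)-one (both C6 epimers)
Conditions: CrCl2, NiCl2 (cat.), DMF, rt; aq. NaHCO3
Reagents that add atoms: none
Why: Nozaki–Hiyama–Kishi coupling, in which zerovalent nickel inserts into the more electrophilic C–Br bond β to the lactone carbonyl (the vinylogous acyl bromide), and the vinylchromium species formed by transmetalation adds to the aldehyde under non-basic conditions; the carbinol centre C6 forms without control and is corrected in steps 11 and 12.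

Step 11
Reactants: 15 3-bromo-4-{(1RS,3S)-3-[(5S)-5-{[tert-butyl(diphenyl)silyl]oxymethyl}-5-methyl-4,5-dihydrofuran-2-yl]-1-hydroxy-3-(triethylsilyloxy)butyl}furan-2(5H)-one
Product: 16 3-bromo-4-{(3S)-3-[(5S)-5-{[tert-butyl(diphenyl)silyl]oxymethyl}-5-methyl-4,5-dihydrofuran-2-yl]-3-(triethylsilyloxy)butanoyl}furan-2(5H)-one
Conditions: SO3·pyridine, DMSO, i-Pr2NEt, CH2Cl2, 0 °C → rt
Reagents that add atoms: none
Why: Parikh–Doering oxidation of the allylic-type secondary alcohol converges both C6 epimers to one ketone under basic conditions.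

Step 12
Reactants: 16 3-bromo-4-{(3S)-3-[(5S)-5-{[tert-butyl(diphenyl)silyl]oxymethyl}-5-methyl-4,5-dihydrofuran-2-yl]-3-(triethylsilyloxy)butanoyl}furan-2(5H)-one
Product: 17 3-bromo-4-{(1S,3S)-3-[(5S)-5-{[tert-butyl(diphenyl)silyl]oxymethyl}-5-methyl-4,5-dihydrofuran-2-yl]-1-hydroxy-3-(triethylsilyloxy)butyl}furan-2(5H)-one
Conditions: (R)-2-methyl-CBS-oxazaborolidine, catecholborane, toluene, −78 °C; aq. NaHCO3
Reagents that add atoms: none
Why: Corey–Bakshi–Shibata reduction, in which the (R)-oxazaborolidine binds the ketone with the fully substituted butenolide carbon C7 as the large group and the C5 methylene as the small group and delivers hydride to give the (6S)-alcohol, by analogy with aryl alkyl ketones and α-substituted enones; catecholborane at −78 °C should not hydroborate the enol ether.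

Step 13
Reactants: 17 3-bromo-4-{(1S,3S)-3-[(5S)-5-{[tert-butyl(diphenyl)silyl]oxymethyl}-5-methyl-4,5-dihydrofuran-2-yl]-1-hydroxy-3-(triethylsilyloxy)butyl}furan-2(5H)-one
Product: 18 (1S,3S)-1-(4-bromo-5-oxo-2,5-dihydrofuran-3-yl)-3-[(5S)-5-{[tert-butyl(diphenyl)silyl]oxymethyl}-5-methyl-4,5-dihydrofuran-2-yl]-3-(triethylsilyloxy)butyl acetate
Conditions: Ac2O, pyridine, DMAP (cat.), CH2Cl2, 0 °C → rt
Reagents that add atoms: acetic anhydride, CC(=O)OC(C)=O
Why: Nucleophile-catalysed acylation of the secondary alcohol installs the C6 acetate of the target and removes the hydroxyl that could spiroketalise onto the enol ether.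

Step 14
Reactants: 18 (1S,3S)-1-(4-bromo-5-oxo-2,5-dihydrofuran-3-yl)-3-[(5S)-5-{[tert-butyl(diphenyl)silyl]oxymethyl}-5-methyl-4,5-dihydrofuran-2-yl]-3-(triethylsilyloxy)butyl acetate
Product: 19 (1S,3S)-1-(4-bromo-5-oxo-2,5-dihydrofuran-3-yl)-3-hydroxy-3-[(5S)-5-(hydroxymethyl)-5-methyl-4,5-dihydrofuran-2-yl]butyl acetate
Conditions: TBAF, AcOH (1:1, excess), THF, 0 °C → rt
Reagents that add atoms: none
Why: Buffered fluoride desilylation removes both remaining silyl groups in one operation, so no selectivity between them is needed, while the acetate, the bromobutenolide and the enol ether tolerate the near-neutral medium.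

Step 15
Reactants: 19 (1S,3S)-1-(4-bromo-5-oxo-2,5-dihydrofuran-3-yl)-3-hydroxy-3-[(5S)-5-(hydroxymethyl)-5-methyl-4,5-dihydrofuran-2-yl]butyl acetate
Product: 20 (1S,3S)-1-(4-bromo-5-oxo-2,5-dihydrofuran-3-yl)-3-[(5S)-5-formyl-5-methyl-4,5-dihydrofuran-2-yl]-3-hydroxybutyl acetate
Conditions: SO3·pyridine, DMSO, i-Pr2NEt, CH2Cl2, 0 °C
Reagents that add atoms: none
Why: Parikh–Doering oxidation of the neopentyl primary alcohol gives a non-enolisable α-alkoxy aldehyde, and the tertiary C4 hydroxyl cannot be oxidised.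

Step 16
Reactants: 20 (1S,3S)-1-(4-bromo-5-oxo-2,5-dihydrofuran-3-yl)-3-[(5S)-5-formyl-5-methyl-4,5-dihydrofuran-2-yl]-3-hydroxybutyl acetate
Product: 24 (4S,6S,10S,8E)-6-acetoxy-11-bromo-4-hydroxy-3,10-epoxy-13-norgermacra-2,7(11),8-trien-12,8-olide, via silyloxyfuran 21 (not isolated), via aldol silyl ether 22 (not isolated), via silyl ether 23 (not isolated)
Conditions: TMSOTf, Et3N, CH2Cl2 (slow addition, high dilution), −78 → 0 °C; DBU, 0 °C → rt; AcOH, TBAF, 0 °C
Reagents that add atoms: none
Why: Soft enolisation gives the 2-silyloxyfuran 21 (O4 is silylated as well), whose γ-carbon C8 adds to the silyl-triflate-activated aldehyde C9 in an intramolecular vinylogous Mukaiyama aldol reaction, and base-induced E1cB loss of silanolate from 22 gives the dienyl lactone; the C8=C9 geometry with C10 cis to C7 is the one the bridged ring can hold, the bromine on C11 offers no leaving group β to the dienolate, and buffered fluoride finally frees O4.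

Step 17
Reactants: 24 (4S,6S,10S,8E)-6-acetoxy-11-bromo-4-hydroxy-3,10-epoxy-13-norgermacra-2,7(11),8-trien-12,8-olide
Product: 25 (4S,6S,10S,8E)-6-acetoxy-4,13-dihydroxy-3,10-epoxygermacra-2,7(11),8-trien-12,8-olide
Conditions: Bu3SnCH2OH, Pd(PPh3)4 (cat.), 1,4-dioxane, 80 °C
Reagents that add atoms: (tributylstannyl)methanol, CCCC[Sn](CCCC)(CCCC)CO
Why: Stille coupling, in which zerovalent palladium inserts into the activated C11–Br bond of the α-bromo enoate much faster than it could ionise the hindered C6 acetate, and transmetalation from the hydroxymethylstannane installs C13 under neutral conditions.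

Step 18
Reactants: 25 (4S,6S,10S,8E)-6-acetoxy-4,13-dihydroxy-3,10-epoxygermacra-2,7(11),8-trien-12,8-olide
Product: 26 (4S,6S,10S,8E)-6,13-diacetoxy-4-hydroxy-3,10-epoxygermacra-2,7(11),8-trien-12,8-olide (CNP0144020.1)
Conditions: Ac2O, pyridine, CH2Cl2, 0 °C
Reagents that add atoms: acetic anhydride, CC(=O)OC(C)=O
Why: Acylation of the primary allylic hydroxyl proceeds while the tertiary C4 hydroxyl is inert under these conditions, which should give the target.

Compound list

1 | (R)-2-methylglycidol, [(2R)-2-methyloxiran-2-yl]methanol | C[C@]1(CO1)CO | starting material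
2 | tert-butyl{[(2S)-2-methyloxiran-2-yl]methoxy}diphenylsilane | C[C@]1(CO1)CO[Si](c2ccccc2)(c2ccccc2)C(C)(C)C | intermediate
3 | (2S)-1-[tert-butyl(diphenyl)silyl]oxy-2-methylpent-4-en-2-ol | C=CC[C@@](C)(CO[Si](c1ccccc1)(c1ccccc1)C(C)(C)C)O | intermediate
4 | (S)-citramalic acid, (2S)-2-hydroxy-2-methylbutanedioic acid | C[C@](O)(CC(=O)O)C(=O)O | starting material
5 | 2-[(4S)-2,2,4-trimethyl-5-oxo-1,3-dioxolan-4-yl]acetic acid | C[C@@]1(CC(=O)O)OC(C)(C)OC1=O | intermediate
6 | (5S)-5-(2-hydroxyethyl)-2,2,5-trimethyl-1,3-dioxolan-4-one | C[C@@]1(CCO)OC(C)(C)OC1=O | intermediate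
7 | (5S)-2,2,5-trimethyl-5-[2-(triethylsilyloxy)ethyl]-1,3-dioxolan-4-one | C[C@@]1(CCO[Si](CC)(CC)CC)OC(C)(C)OC1=O | intermediate
8 | potassium (2S)-1-[tert-butyl(diphenyl)silyl]oxy-2-methylpent-4-en-2-olate | C=CC[C@@](C)(CO[Si](c1ccccc1)(c1ccccc1)C(C)(C)C)[O-].[K+] | intermediate
9 | potassium alkoxide at O4 of the ester (10 without the O4 silyl group) | C=CC[C@@](C)(CO[Si](c1ccccc1)(c1ccccc1)C(C)(C)C)OC(=O)[C@@](C)([O-])CCO[Si](CC)(CC)CC.[K+] | intermediate
10 | (2S)-1-[tert-butyl(diphenyl)silyl]oxy-2-methylpent-4-en-2-yl (2S)-2-methyl-2,4-bis(triethylsilyloxy)butanoate (key-step precursor) | C=CC[C@@](C)(CO[Si](c1ccccc1)(c1ccccc1)C(C)(C)C)OC(=O)[C@@](C)(O[Si](CC)(CC)CC)CCO[Si](CC)(CC)CC | intermediate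
11 | tert-butyl({(2S)-2-methyl-5-[(2S)-2,4-bis(triethylsilyloxy)butan-2-yl]-2,3-dihydrofuran-2-yl}methoxy)diphenylsilane (key-step product) | CC(C)(C)[Si](c1ccccc1)(c1ccccc1)OC[C@]2(C)CC=C(O2)[C@@](C)(O[Si](CC)(CC)CC)CCO[Si](CC)(CC)CC | intermediate
12 | (3S)-3-[(5S)-5-{[tert-butyl(diphenyl)silyl]oxymethyl}-5-methyl-4,5-dihydrofuran-2-yl]-3-(triethylsilyloxy)butan-1-ol | CC(C)(C)[Si](c1ccccc1)(c1ccccc1)OC[C@]2(C)CC=C(O2)[C@@](C)(O[Si](CC)(CC)CC)CCO | intermediate
13 | (3S)-3-[(5S)-5-{[tert-butyl(diphenyl)silyl]oxymethyl}-5-methyl-4,5-dihydrofuran-2-yl]-3-(triethylsilyloxy)butanal | CC(C)(C)[Si](c1ccccc1)(c1ccccc1)OC[C@]2(C)CC=C(O2)[C@@](C)(O[Si](CC)(CC)CC)CC=O | intermediate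
14 | 3,4-dibromofuran-2(5H)-one | O=C1OCC(Br)=C1Br | starting material
15 | 3-bromo-4-{(1RS,3S)-3-[(5S)-5-{[tert-butyl(diphenyl)silyl]oxymethyl}-5-methyl-4,5-dihydrofuran-2-yl]-1-hydroxy-3-(triethylsilyloxy)butyl}furan-2(5H)-one (C6 epimers) | CC(C)(C)[Si](c1ccccc1)(c1ccccc1)OC[C@]2(C)CC=C(O2)[C@@](C)(O[Si](CC)(CC)CC)CC(O)C3=C(Br)C(=O)OC3 | intermediate
16 | 3-bromo-4-{(3S)-3-[(5S)-5-{[tert-butyl(diphenyl)silyl]oxymethyl}-5-methyl-4,5-dihydrofuran-2-yl]-3-(triethylsilyloxy)butanoyl}furan-2(5H)-one | CC(C)(C)[Si](c1ccccc1)(c1ccccc1)OC[C@]2(C)CC=C(O2)[C@@](C)(O[Si](CC)(CC)CC)CC(=O)C3=C(Br)C(=O)OC3 | intermediate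
17 | 3-bromo-4-{(1S,3S)-3-[(5S)-5-{[tert-butyl(diphenyl)silyl]oxymethyl}-5-methyl-4,5-dihydrofuran-2-yl]-1-hydroxy-3-(triethylsilyloxy)butyl}furan-2(5H)-one | CC(C)(C)[Si](c1ccccc1)(c1ccccc1)OC[C@]2(C)CC=C(O2)[C@@](C)(O[Si](CC)(CC)CC)C[C@H](O)C3=C(Br)C(=O)OC3 | intermediate
18 | (1S,3S)-1-(4-bromo-5-oxo-2,5-dihydrofuran-3-yl)-3-[(5S)-5-{[tert-butyl(diphenyl)silyl]oxymethyl}-5-methyl-4,5-dihydrofuran-2-yl]-3-(triethylsilyloxy)butyl acetate | CC(C)(C)[Si](c1ccccc1)(c1ccccc1)OC[C@]2(C)CC=C(O2)[C@@](C)(O[Si](CC)(CC)CC)C[C@H](OC(C)=O)C3=C(Br)C(=O)OC3 | intermediate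
19 | (1S,3S)-1-(4-bromo-5-oxo-2,5-dihydrofuran-3-yl)-3-hydroxy-3-[(5S)-5-(hydroxymethyl)-5-methyl-4,5-dihydrofuran-2-yl]butyl acetate | OC[C@]1(C)CC=C(O1)[C@@](C)(O)C[C@H](OC(C)=O)C2=C(Br)C(=O)OC2 | intermediate
20 | (1S,3S)-1-(4-bromo-5-oxo-2,5-dihydrofuran-3-yl)-3-[(5S)-5-formyl-5-methyl-4,5-dihydrofuran-2-yl]-3-hydroxybutyl acetate | O=C[C@]1(C)CC=C(O1)[C@@](C)(O)C[C@H](OC(C)=O)C2=C(Br)C(=O)OC2 | intermediate
21 | O4-trimethylsilyl ether of 20 with the butenolide as its 3-bromo-2-(trimethylsilyloxy)furan | O=C[C@]1(C)CC=C(O1)[C@@](C)(O[Si](C)(C)C)C[C@H](OC(C)=O)c2coc(O[Si](C)(C)C)c2Br | intermediate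
22 | macrocyclic aldol with the C8–C9 bond closed, C9–OSiMe3 and O4–SiMe3 (C8/C9 epimers), butenolide restored | C[Si](C)(C)OC1[C@]2(C)CC=C(O2)[C@@](C)(O[Si](C)(C)C)C[C@H](OC(C)=O)C3=C(Br)C(=O)OC13 | intermediate
23 | (4S,6S,10S,8E)-6-acetoxy-11-bromo-4-(trimethylsilyloxy)-3,10-epoxy-13-norgermacra-2,7(11),8-trien-12,8-olide | BrC1=C2/C(=C\[C@]3(C)CC=C(O3)[C@@](C)(O[Si](C)(C)C)C[C@@H]2OC(C)=O)OC1=O | intermediate
24 | (4S,6S,10S,8E)-6-acetoxy-11-bromo-4-hydroxy-3,10-epoxy-13-norgermacra-2,7(11),8-trien-12,8-olide | BrC1=C2/C(=C\[C@]3(C)CC=C(O3)[C@@](C)(O)C[C@@H]2OC(C)=O)OC1=O | intermediate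
25 | (4S,6S,10S,8E)-6-acetoxy-4,13-dihydroxy-3,10-epoxygermacra-2,7(11),8-trien-12,8-olide | OCC1=C2/C(=C\[C@]3(C)CC=C(O3)[C@@](C)(O)C[C@@H]2OC(C)=O)OC1=O | intermediate
26 | (4S,6S,10S,8E)-6,13-diacetoxy-4-hydroxy-3,10-epoxygermacra-2,7(11),8-trien-12,8-olide (CNP0144020.1) | CC(=O)OCC1=C2/C(=C\[C@]3(C)CC=C(O3)[C@@](C)(O)C[C@@H]2OC(C)=O)OC1=O | target

Total step count: 18
Longest linear sequence: 16 steps (from 4 through steps 3–18 to 26)

Steps most likely to fail

Step 16 (closure of the ten-membered ring). The chain ends may not meet, so that oligomerisation or plain loss of the silyl enol ether wins over closure of the strained oxygen-bridged ring, or the silyl triflate may ionise the C6 acetate next to the electron-rich silyloxyfuran. The fallback separates ring formation from dehydration and uses no Lewis acid. It sets out from 20: catalytic DBU in acetonitrile at high dilution should give, by a direct and reversible base-catalysed vinylogous aldol addition, the macrocyclic aldol F1. Acetylation of its secondary C9 hydroxyl (Ac2O, pyridine, DMAP, 0 °C; the tertiary hydroxyl stays free) gives the aldol acetate F2, and DBU then eliminates acetic acid by the E1cB path to come back to the route at 24.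

Step 6 (ester between two fully substituted carbinol carbons). Acyl transfer may stall at the hindered carbonyl, or the silyl group may shift from O9 to the C10 alkoxide before acylation, which would lead to the primary ester. The fallback changes both the acyl donor and the nucleophile. It sets out from 7: hydrolysis with LiOH in THF/water gives the hydroxy acid F3, and TESOTf with 2,6-lutidine gives the silyl ester F4. (COCl)2 with catalytic DMF converts this under neutral conditions into the acid chloride F5. Alcohol 3 is deprotonated with n-BuLi in THF at −78 °C to the lithium alkoxide F6, which migrates silyl groups far more slowly than the potassium salt, and its acylation by F5 comes back to the route at 10.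

Step 7 (key step). The shielded ester may not react with the alkylidene at all, or it may be ethylidenated without ring closure. The fallback divides the event into two known reactions. It sets out from 10: methylenation of the ester carbonyl with Cp2Ti(CH3)2 in toluene at 65 °C gives the acyclic enol ether F7. Ring-closing enol ether–olefin metathesis with the second-generation Grubbs catalyst RuCl2(=CHPh)(PCy3)(H2IMes), with loss of ethene, then comes back to the route at 11.

Further compounds

F1 | step 16 | macrocyclic aldol with the C8–C9 bond closed and a free C9 hydroxyl (C8/C9 epimers), C4–OH free, C6–OAc, Br on C11 | OC1[C@]2(C)CC=C(O2)[C@@](C)(O)C[C@H](OC(C)=O)C3=C(Br)C(=O)OC13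
F2 | step 16 | C9 acetate of F1 | CC(=O)OC1[C@]2(C)CC=C(O2)[C@@](C)(O)C[C@H](OC(C)=O)C3=C(Br)C(=O)OC13
F3 | step 6 | (2S)-2-hydroxy-2-methyl-4-(triethylsilyloxy)butanoic acid | C[C@](O)(CCO[Si](CC)(CC)CC)C(=O)O
F4 | step 6 | triethylsilyl (2S)-2-methyl-2,4-bis(triethylsilyloxy)butanoate | C[C@](O[Si](CC)(CC)CC)(CCO[Si](CC)(CC)CC)C(=O)O[Si](CC)(CC)CC
F5 | step 6 | (2S)-2-methyl-2,4-bis(triethylsilyloxy)butanoyl chloride | C[C@](O[Si](CC)(CC)CC)(CCO[Si](CC)(CC)CC)C(Cl)=O
F6 | step 6 | lithium (2S)-1-[tert-butyl(diphenyl)silyl]oxy-2-methylpent-4-en-2-olate | C=CC[C@@](C)(CO[Si](c1ccccc1)(c1ccccc1)C(C)(C)C)[O-].[Li+]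
F7 | step 7 | acyclic enol ether, 10 with C3=CH2 in place of C3=O | C=CC[C@@](C)(CO[Si](c1ccccc1)(c1ccccc1)C(C)(C)C)OC(=C)[C@@](C)(O[Si](CC)(CC)CC)CCO[Si](CC)(CC)CC
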